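## Structural features

The target is the 4-hydroxy-3-methoxybenzoate (vanillate) of a guaiane-type hydroazulenol. A cyclopentene (C1–C2–C3=C4(Me)–C5) shares the C1–C5 bond with a cycloheptene (C5–C6–C7(iPr)–C8(O-acyl)–C9–C10(Me)=C1); these guaiane locants are used in all discussion below, also for the bicyclo[3.1.0]hexane intermediates, whose systematic names carry their own locants. The two alkenes are skipped: C1=C10 is tetrasubstituted, C3=C4 is trisubstituted, and both C2 and C5 are doubly allylic. There are three stereocentres (5R,7R,8S): C7 and C8 are adjacent with isopropyl and acyloxy trans, C5 lies one methylene away, and H5 and H8 share one face while H7 is on the other. The fragile elements are the doubly allylic C5–H and C2–H2 (alkene migration into conjugation under acid, base or metal hydrides; autoxidation), the free phenol and the hindered secondary ester. The real difficulty is to relate C5 to the remote C8 across a flexible seven-membered ring, and then to set C7, without moving either alkene. The key step uses the fact that C8–C9 is allylic to C1=C10 and that C6–C7 can carry a second alkene: a retro-[3,3] shift turns C9–C10=C1 and C8–C7=C6 into two alkenyl groups on a cyclopropane C1–C5–C6, so that ring strain pays for the seven-membered ring and the C8 configuration is stored in an alkene geometry.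

## Logic of the disconnections

**27 ⇒ 23 + 25 (through 26).** The acyl C–O bond at C8 is cut last, because acylation keeps the C8 configuration and the ester need not survive any earlier step. The phenol is masked as the acetate in 25, made from 24. The forward step must acylate a hindered secondary alcohol without acid, and the unmasking must spare the alkyl benzoate.

**23 ⇒ 22.** The C7–H and C6–H bonds are removed to give the C6=C7 alkene. This deletes the C7 stereocentre and leaves an allylic alcohol whose hydroxyl can deliver hydrogen to its own face. The forward step needs syn delivery and selectivity for one alkene out of three.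

**22 ⇒ 21 ⇒ 20 (key).** After the O–Si bond, C8–C9 is cut and C1–C6 is reconnected with transposition of both alkenes. The seven-membered ring and the C8 stereocentre are exchanged for a bicyclo[3.1.0]hexene and an enol ether geometry. The forward step demands the E enol ether and a cis relation of the two alkenyl groups. In the boat geometry the E isomer (silyloxy trans to the cyclopropane carbon) places H8 cis to H5, as in 27.

**20 ⇒ 19 ⇒ 18.** The C7–isopropyl bond is cut, then the C7–O(triflate) bond. Enolising an aldehyde whose α-carbon bears a cyclopropyl CH and an isopropyl CH offers no steric basis for E selectivity. The geometry is therefore made at a ketone enolate in which the two oxygens prefer to be cis, and is passed on by a stereoretentive coupling. The demands are O,O-cis enolisation and a coupling cold enough to keep 20 intact.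

**18 ⇒ 17 ⇒ 16.** The C7–C8 bond is cut: a one-carbon hydroxymethyl unit is joined to the aldehyde carbon by polarity reversal. This reduces the side chain to a formyl group; the forward step must be a crossed acyloin reaction, not a homocoupling.

**16 ⇒ 15 ⇒ 14.** Oxidation level and O–Si are adjusted; no skeletal bond is cut. The exo aldehyde is the stable epimer, so no stereochemical demand arises.

**14 ⇒ 13 ⇒ 12.** The C4–CH3 bond is cut through the enol triflate back to the C4 ketone. The ketone is the natural product of a diazoketone cyclopropanation and can enolise only toward C3, so the alkene position is not in question.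

**12 ⇒ 11.** Both cyclopropane bonds from C5 (C5–C1 and C5–C6) are cut. This removes both rings and all three ring stereocentres at once. The forward carbene addition must choose C1=C6 over the isopropenyl alkene, transfer the alkene geometry, and select one alkene face.

**11 ⇒ 9 (through 10).** The C5=N2 unit is removed. The forward step needs regioselective activation of the methyl side of a methyl ketone.

**9 ⇒ 6 + 7 (through 8).** The C2–C3 bond is cut between an allylic electrophile and a three-carbon ketone enolate equivalent. The demands are monoalkylation and SN2 (not SN2′) substitution.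

**6 ⇒ 4 (through 5) ⇒ 2 + 3, and 2 ⇒ 1.** The C1–isopropenyl bond and the C6–H bond are cut. An alkoxide-directed anti addition across an alkynol builds the trisubstituted alkene, with the CH2O group cis to isopropenyl, in one step. The demands are addition at the alkyne carbon next to the free hydroxymethyl group and anti stereochemistry; 2 comes from 1 by monoprotection.

## Other disconnections considered

Alternative 1: Büchner ring expansion. The cut removes C5–C1 and C5–C6, so that the carbene carbon C5 is taken out of a benzene ring that already holds C1 and C6–C10 with the methyl, isopropyl and oxygen substituents. In the forward direction the diazoketone 1-diazo-4-[4-methoxy-2-methyl-5-(propan-2-yl)phenyl]butan-2-one A1 would be decomposed with Cu(MeCN)4PF6 (monovalent copper) and a chiral bis(oxazoline). Carbene addition across the arene bond C1–C6 of A1 followed by 6π electrocyclic ring opening would give the azulenone (8aS)-6-methoxy-4-methyl-7-(propan-2-yl)-3,8a-dihydroazulen-1(2H)-one A2 with both rings closed.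
- In favour: both rings and fourteen of the fifteen skeletal carbons arrive in one step from an aromatic precursor only a few steps from commerce. On step economy up to the bicyclic skeleton this alternative is better than the chosen plan. It is equal to it in relying on a carbenoid generated with Cu(MeCN)4PF6 and a bis(oxazoline) ligand.
- Against: A2 has a single stereocentre (C5), which is α to the C4 ketone and doubly allylic, so enolisation and 1,5-hydrogen shifts should erase it or move the triene into conjugation. The C4 ketone of A2 must become C4–Me with C3=C4, although the more acidic α-position is C5. The C8 enol ether must be reduced to an sp3 carbinol of defined configuration and C6=C7 must be saturated with C7 controlled, both on a cycloheptatriene with no directing group. The carbene from A1 must also choose C1–C6 over C1–C10.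
- Comparison: structurally the chosen plan spends more steps before its key step, but that step delivers the seven-membered ring with C5 and C8 defined and every alkene in its final place, whereas Alternative 1 reaches the ring system sooner and postpones all stereochemical and redox problems to a labile triene. Mechanistically both end in a pericyclic step (electrocyclic opening against a sigmatropic shift). On overall step economy the early gain of Alternative 1 is likely to be spent again in the corrections after A2 .

Alternative 2: transannular epoxide–olefin cyclisation. The cut is C1–C5, which opens both rings to a ten-membered carbocycle. In the forward direction germacrone, (3E,7E)-3,7-dimethyl-10-(propan-2-ylidene)cyclodeca-3,7-dien-1-one A3 , would be reduced at C8, silylated and epoxidised at C4=C5 to the epoxide (4S,5S,8S)-8-[(tert-butyldimethylsilyl)oxy]-4,5-epoxygermacra-1(10),7(11)-diene A4 . Acid would open the epoxide of A4 at C5 with attack by C1, and loss of the C1 proton from the C10 cation would give the tertiary alcohol (4S,5S,8S)-8-[(tert-butyldimethylsilyl)oxy]guaia-1(10),7(11)-dien-4-ol A5 with the five- and seven-membered rings formed together.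
- In favour: A3 is a commercial natural product that already has all fifteen carbons, the C8 oxygen and the C1=C10 alkene. The guaiane skeleton of A5 would be reached in about four steps and the whole route would be roughly half as long as the chosen one; on step economy this alternative is clearly better. The later hydroxyl-directed hydrogenation of C7=C11 uses the same logic as the chosen endgame and is equal to it.
- Against: A3 has no stereocentre, so the absolute configuration must come from an asymmetric reduction at C8. The relative configuration of C8 and C5 then rests on face-selective epoxidation of a conformationally mobile ten-membered ring with three alkenes competing, so A4 may not be accessible as one isomer. The C10 cation can lose a proton in three directions. The C4 hydroxyl of A5 must be eliminated toward C3 only, next to the doubly allylic C5. The ten-membered 1,5-diene of A3 is also prone to thermal [3,3] rearrangement with ring contraction.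
- Comparison: structurally Alternative 2 is the most direct. Mechanistically it is a cationic cascade with several product-determining branch points, whereas the chosen concerted shift has one product channel. The chosen plan is longer, but each stereocentre has a single identified control element.

Alternative 3: allenic Pauson–Khand bicyclisation. The cut removes C1–C5, C2–C3 and C3–C4, with C3 supplied as a carbonyl carbon. In the forward direction the allenyne tert-butyldimethyl{[(5S,6R)-3-methyl-6-(propan-2-yl)deca-1,2-dien-8-yn-5-yl]oxy}silane A6 , with [Rh(CO)2Cl]2 (monovalent rhodium) under CO, would combine its alkyne, its distal allene π bond and CO. The product would be the cross-conjugated dienone (7R,8S)-8-[(tert-butyldimethylsilyl)oxy]guaia-1(10),4-dien-3-one A7 .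
- In favour: both rings form in one step. C7 and C8 are fixed in the open chain of A6 by reliable aldol-type chemistry, so no chemoselective hydrogenation is needed; on the control of C7 this alternative is better than the chosen plan. C1=C10 arrives in place.
- Against: A7 carries an unwanted C3 carbonyl and has the alkene at C4=C5. C5 must be created last, by 1,2-reduction of the C3 carbonyl of A7 followed by reductive 1,3-transposition. Its configuration then depends on a reagent-controlled reduction of a cross-conjugated dienone whose C2 protons are doubly activated. A6 itself needs about nine steps (allene, syn aldol, alkyne).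
- Comparison: the total step count should be about equal to that of the chosen plan. Mechanistically it is a metal-mediated [2+2+1] against a reagent-free thermal shift. Structurally the chosen plan sets C5 first by catalysis and transmits it to C8 pericyclically; Alternative 3 sets C7 and C8 first and leaves C5 to a three-step relay.

Key step: step 15

**Assumption:** the sense of induction of the carbenoid formed from 11 with [Cu(MeCN)4]PF6 (monovalent copper) and the bis(oxazoline) cannot be derived with certainty; the (S,S)-ligand is written for (1S,5S,6S)-12, and the (R,R)-ligand would serve if the opposite sense applied.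

**Remark:** 3 (as its THF solution) and 7 are taken as catalogue reagents; 7 is otherwise the condensation product of acetone and cyclohexylamine.

**Remark:** the E enol ether 20 leads to (5R,8S)-21, which matches 27 at C5 and C8; the E geometry is built at a ketone enolate (steps 13 and 14), and [Rh(nbd)(dppb)]BF4 is preferred to [Ir(cod)(PCy3)(py)]PF6 for the directed hydrogenation (step 17).

## Route

Step 1
Reactants: 1 but-2-yne-1,4-diol
Product: 2 4-[(tert-butyldimethylsilyl)oxy]but-2-yn-1-ol
Conditions: NaH (1.0 equiv), THF, 0 °C; TBSCl (1.0 equiv), 0→25 °C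
Reagents that add atoms: tert-butyldimethylsilyl chloride, CC(C)(C)[Si](C)(C)Cl
Why: Monosilylation of a symmetrical diol through its sparingly soluble monosodium alkoxide, which is silylated once, so the mono-ether should predominate over the bis-ether.

Step 2
Reactants: 2 4-[(tert-butyldimethylsilyl)oxy]but-2-yn-1-ol; 3 isopropenylmagnesium bromide
Product: 4 (2E)-4-[(tert-butyldimethylsilyl)oxy]-2-(prop-1-en-2-yl)but-2-en-1-ol
Conditions: 3 (3.5 equiv), THF, 65 °C; then H2O, 0 °C
Reagents that add atoms: none
Why: Alkoxide-directed anti-carbomagnesiation of a 2-alkyn-1-ol: the magnesium alkoxide steers the alkenyl Grignard reagent to the proximal alkyne carbon (C1) and holds magnesium on C6 in a five-membered chelate, so protonation leaves CH2OTBS cis to isopropenyl. This alkene geometry later becomes the exo, cis-dialkenyl relationship on the cyclopropane.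

Step 3
Reactants: 4 (2E)-4-[(tert-butyldimethylsilyl)oxy]-2-(prop-1-en-2-yl)but-2-en-1-ol
Product: 6 {[(2E)-3-(bromomethyl)-4-methylpenta-2,4-dien-1-yl]oxy}(tert-butyl)dimethylsilane, via allylic mesylate 5 (not isolated)
Conditions: MsCl, Et3N, CH2Cl2, −40 °C; then LiBr, THF, 0 °C
Reagents that add atoms: methanesulfonyl chloride, CS(=O)(=O)Cl (in 5 only); lithium bromide, [Li+].[Br-]
Why: Mesylation followed by SN2 displacement with bromide at the primary allylic carbon; the cold, acid-free conditions should keep the alkene geometry and the silyl ether.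

Step 4
Reactants: 6 {[(2E)-3-(bromomethyl)-4-methylpenta-2,4-dien-1-yl]oxy}(tert-butyl)dimethylsilane; 7 N-(propan-2-ylidene)cyclohexanamine
Product: 9 (5Z)-7-[(tert-butyldimethylsilyl)oxy]-5-(prop-1-en-2-yl)hept-5-en-2-one, via alkylated imine 8 (not isolated)
Conditions: 7, LiN(iPr)2, THF, −78→0 °C; 6, −78→−20 °C; then AcOH/NaOAc buffer (pH 4.5), H2O, 25 °C
Reagents that add atoms: water, O
Why: Metalloenamine alkylation: the lithiated acetone imine reacts once by SN2 at the primary allylic bromide and forms C2–C3, and buffered hydrolysis releases the methyl ketone without touching the silyl ether.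

Step 5
Reactants: 9 (5Z)-7-[(tert-butyldimethylsilyl)oxy]-5-(prop-1-en-2-yl)hept-5-en-2-one
Product: 11 (5Z)-7-[(tert-butyldimethylsilyl)oxy]-1-diazo-5-(prop-1-en-2-yl)hept-5-en-2-one, via trifluoroacetyl diketone 10 (not isolated)
Conditions: LiN(SiMe3)2, THF, −78 °C; CF3CO2CH2CF3, −78 °C; then 4-acetamidobenzenesulfonyl azide, Et3N, H2O (1 equiv), MeCN, 25 °C
Reagents that add atoms: 2,2,2-trifluoroethyl trifluoroacetate, O=C(OCC(F)(F)F)C(F)(F)F (in 10 only); 4-acetamidobenzenesulfonyl azide, CC(=O)Nc1ccc(cc1)S(=O)(=O)N=[N+]=[N-]
Why: Detrifluoroacetylative diazo transfer: kinetic deprotonation at the methyl group, C-trifluoroacetylation and transfer of N2 with loss of the trifluoroacetyl group give the terminal diazoketone without diazomethane.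

Step 6
Reactants: 11 (5Z)-7-[(tert-butyldimethylsilyl)oxy]-1-diazo-5-(prop-1-en-2-yl)hept-5-en-2-one
Product: 12 (1S,5S,6S)-6-{[(tert-butyldimethylsilyl)oxy]methyl}-5-(prop-1-en-2-yl)bicyclo[3.1.0]hexan-2-one
Conditions: [Cu(MeCN)4]PF6 (5 mol %, monovalent copper), (S,S)-tBu-box (6 mol %), CH2Cl2, 40 °C, slow addition of 11
Reagents that add atoms: none
Why: Intramolecular cyclopropanation by the carbenoid formed with [Cu(MeCN)4]PF6 and the bis(oxazoline): C5 adds to the proximal trisubstituted alkene C1=C6 (five-membered ring mode, preferred over addition to the isopropenyl group) and transfers the alkene geometry, so CH2OTBS ends exo and cis to isopropenyl. The chiral ligand selects the alkene face and thereby sets C1, C5 and C6 together.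

Step 7
Reactants: 12 (1S,5S,6S)-6-{[(tert-butyldimethylsilyl)oxy]methyl}-5-(prop-1-en-2-yl)bicyclo[3.1.0]hexan-2-one
Product: 13 (1S,5S,6S)-6-{[(tert-butyldimethylsilyl)oxy]methyl}-5-(prop-1-en-2-yl)bicyclo[3.1.0]hex-2-en-2-yl trifluoromethanesulfonate
Conditions: KN(SiMe3)2, THF, −78 °C; PhNTf2, −78→0 °C
Reagents that add atoms: N-phenylbis(trifluoromethanesulfonimide), O=S(=O)(N(c1ccccc1)S(=O)(=O)C(F)(F)F)C(F)(F)F
Why: Enol triflate formation; the ketone can enolise only toward C3 because C5 is a cyclopropane bridgehead, so one regioisomer is expected.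

Step 8
Reactants: 13 (1S,5S,6S)-6-{[(tert-butyldimethylsilyl)oxy]methyl}-5-(prop-1-en-2-yl)bicyclo[3.1.0]hex-2-en-2-yl trifluoromethanesulfonate
Product: 14 tert-butyldimethyl{[(1R,5R,6S)-2-methyl-5-(prop-1-en-2-yl)bicyclo[3.1.0]hex-2-en-6-yl]methoxy}silane
Conditions: MeZnCl, Pd(PPh3)4 (5 mol %, zerovalent palladium), THF, 25 °C
Reagents that add atoms: methylzinc chloride, C[Zn]Cl
Why: Negishi coupling of the cyclopentenyl triflate installs the C4 methyl group and fixes C3=C4; an unactivated vinylcyclopropane is not opened by Pd(PPh3)4. The change of descriptors from 13 to 14 reflects substituent priorities only.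

Step 9
Reactants: 14 tert-butyldimethyl{[(1R,5R,6S)-2-methyl-5-(prop-1-en-2-yl)bicyclo[3.1.0]hex-2-en-6-yl]methoxy}silane
Product: 15 [(1R,5R,6S)-2-methyl-5-(prop-1-en-2-yl)bicyclo[3.1.0]hex-2-en-6-yl]methanol
Conditions: Bu4NF, THF, 0 °C
Reagents that add atoms: none
Why: Fluoride cleavage of the primary silyl ether; nothing else in 14 responds to fluoride.

Step 10
Reactants: 15 [(1R,5R,6S)-2-methyl-5-(prop-1-en-2-yl)bicyclo[3.1.0]hex-2-en-6-yl]methanol
Product: 16 (1R,5R,6S)-2-methyl-5-(prop-1-en-2-yl)bicyclo[3.1.0]hex-2-ene-6-carbaldehyde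
Conditions: Dess–Martin periodinane, pyridine, CH2Cl2, 0 °C
Reagents that add atoms: none
Why: Dess–Martin oxidation under buffered conditions; the exo aldehyde is the stable epimer. It may equilibrate with its retro-Claisen valence isomer, which step 11 draws back through the aldehyde.

Step 11
Reactants: 16 (1R,5R,6S)-2-methyl-5-(prop-1-en-2-yl)bicyclo[3.1.0]hex-2-ene-6-carbaldehyde
Product: 17 2-hydroxy-1-[(1R,5R,6S)-2-methyl-5-(prop-1-en-2-yl)bicyclo[3.1.0]hex-2-en-6-yl]ethan-1-one
Conditions: (CH2O)n, 3-ethylbenzothiazolium bromide (10 mol %), Et3N (20 mol %), EtOH, 60 °C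
Reagents that add atoms: paraformaldehyde (as formaldehyde), C=O
Why: Thiazolium-carbene crossed acyloin reaction (hydroxymethylation): the Breslow intermediate of 16 adds to formaldehyde and gives the 1-hydroxy-2-ketone, which brings in C8 at the right oxidation level.

Step 12
Reactants: 17 2-hydroxy-1-[(1R,5R,6S)-2-methyl-5-(prop-1-en-2-yl)bicyclo[3.1.0]hex-2-en-6-yl]ethan-1-one
Product: 18 2-[(tert-butyldimethylsilyl)oxy]-1-[(1R,5R,6S)-2-methyl-5-(prop-1-en-2-yl)bicyclo[3.1.0]hex-2-en-6-yl]ethan-1-one
Conditions: TBSCl, imidazole, CH2Cl2, 0 °C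
Reagents that add atoms: tert-butyldimethylsilyl chloride, CC(C)(C)[Si](C)(C)Cl
Why: Imidazole-mediated O-silylation of the primary α-hydroxy group.

Step 13
Reactants: 18 2-[(tert-butyldimethylsilyl)oxy]-1-[(1R,5R,6S)-2-methyl-5-(prop-1-en-2-yl)bicyclo[3.1.0]hex-2-en-6-yl]ethan-1-one
Product: 19 (1Z)-2-[(tert-butyldimethylsilyl)oxy]-1-[(1R,5R,6S)-2-methyl-5-(prop-1-en-2-yl)bicyclo[3.1.0]hex-2-en-6-yl]ethenyl trifluoromethanesulfonate
Conditions: LiN(SiMe3)2, THF, −78 °C; N-(5-chloropyridin-2-yl)bis(trifluoromethanesulfonimide), −78→−40 °C; cold work-up, used at once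
Reagents that add atoms: N-(5-chloropyridin-2-yl)bis(trifluoromethanesulfonimide), O=S(=O)(N(c1ccc(Cl)cn1)S(=O)(=O)C(F)(F)F)C(F)(F)F
Why: Enol triflate formation from a kinetic enolate that can form only toward C8; the two oxygens should end cis (lithium bridging, dipole alignment and avoidance of allylic strain with the cyclopropane carbon), and O-triflation at low temperature keeps this geometry, which places OTBS trans to C6. The triflate is itself a cis-dialkenylcyclopropane with OTBS outside, so any premature rearrangement still converges on 21 after step 14.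

Step 14
Reactants: 19 (1Z)-2-[(tert-butyldimethylsilyl)oxy]-1-[(1R,5R,6S)-2-methyl-5-(prop-1-en-2-yl)bicyclo[3.1.0]hex-2-en-6-yl]ethenyl trifluoromethanesulfonate
Product: 20 tert-butyldimethyl({(1E)-3-methyl-2-[(1R,5R,6S)-2-methyl-5-(prop-1-en-2-yl)bicyclo[3.1.0]hex-2-en-6-yl]but-1-en-1-yl}oxy)silane
Conditions: iPrMgCl, Fe(acac)3 (5 mol %, trivalent iron), THF/NMP, −30 °C, 15 min; cold work-up
Reagents that add atoms: isopropylmagnesium chloride, CC(C)[Mg]Cl
Why: Fe(acac)3-catalysed alkyl–alkenyl cross-coupling replaces OTf by isopropyl with retention of alkene geometry, giving the E enol ether (silyloxy cis to isopropyl, trans to the cyclopropane carbon). The low temperature keeps 20 from rearranging before it is heated deliberately.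

Step 15
Reactants: 20 tert-butyldimethyl({(1E)-3-methyl-2-[(1R,5R,6S)-2-methyl-5-(prop-1-en-2-yl)bicyclo[3.1.0]hex-2-en-6-yl]but-1-en-1-yl}oxy)silane
Product: 21 (5R,8S)-8-[(tert-butyldimethylsilyl)oxy]guaia-1(10),3,6-triene
Conditions: PhMe (degassed, base-washed glass, trace BHT), 70 °C
Reagents that add atoms: none
Why: Cis-divinylcyclopropane–cycloheptadiene rearrangement, a concerted strain-release [3,3] sigmatropic shift through a boat transition state in which the isopropenyl group on C1 and the enol ether on C6 both lie over the three-membered ring. The closest known reaction type is the thermal rearrangement of cis-1,2-dialkenylcyclopropanes to cyclohepta-1,4-dienes used for fused seven-membered rings. The seven-membered ring closes by ring expansion from three to seven atoms: the alkene termini C9 and C8 bond while the cyclopropane bond C1–C6 breaks, and C1=C10 and C6=C7 appear in its place. C8 is the only new stereocentre and is controlled by the enol ether geometry inside the enforced boat: in the E isomer the silyloxy group points away from the ring and H8 points toward H5, so H8 and H5 end cis (8S with 5R). C5 lies outside the reacting array and keeps its configuration. The step needs E geometry, the cis relation of the two alkenyl groups and a temperature below that at which a Z isomer would react; these are secured by steps 13 and 14, by the exo position of the C6 substituent fixed in steps 2 and 6, and by the lower barrier of the isomer without an inside substituent. No retro-ene path competes, because neither alkenyl group has a cis alkyl C–H neighbour on the cyclopropane.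

Step 16
Reactants: 21 (5R,8S)-8-[(tert-butyldimethylsilyl)oxy]guaia-1(10),3,6-triene
Product: 22 (5R,8S)-guaia-1(10),3,6-trien-8-ol
Conditions: Bu4NF, AcOH (1:1), THF, 0 °C
Reagents that add atoms: none
Why: Buffered fluoride desilylation of the secondary allylic silyl ether, mild enough not to move the skipped alkenes. Any Z enol ether carried through is cleaved to a polar aldehyde and removed here.

Step 17
Reactants: 22 (5R,8S)-guaia-1(10),3,6-trien-8-ol
Product: 23 (5R,7R,8S)-guaia-1(10),3-dien-8-ol
Conditions: [Rh(nbd)(dppb)]BF4 (5 mol %, monovalent rhodium), H2 (50 bar), CH2Cl2, 25 °C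
Reagents that add atoms: none
Why: Hydroxyl-directed homogeneous hydrogenation: the cationic rhodium centre of [Rh(nbd)(dppb)]BF4 binds the C8 hydroxyl and delivers H2 to the neighbouring C6=C7 from the hydroxyl face, so H7 ends cis to O8 and the isopropyl group trans (7R). This catalyst class does not turn over the unfunctionalised trisubstituted C3=C4 or the tetrasubstituted C1=C10, which is why it is preferred here to the more active [Ir(cod)(PCy3)(py)]PF6.

Step 18
Reactants: 24 vanillic acid
Product: 25 4-acetoxy-3-methoxybenzoic acid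
Conditions: Ac2O, pyridine, 25 °C; aqueous work-up
Reagents that add atoms: acetic anhydride, CC(=O)OC(C)=O
Why: Acetylation of the phenol with acetic anhydride in pyridine; the aqueous work-up returns the free carboxylic acid.

Step 19
Reactants: 23 (5R,7R,8S)-guaia-1(10),3-dien-8-ol; 25 4-acetoxy-3-methoxybenzoic acid
Product: 26 (5R,7R,8S)-guaia-1(10),3-dien-8-yl 4-acetoxy-3-methoxybenzoate
Conditions: DCC, DMAP, CH2Cl2, 0→25 °C
Reagents that add atoms: none
Why: Steglich esterification acylates the hindered secondary alcohol under neutral conditions with retention at C8.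

Step 20
Reactants: 26 (5R,7R,8S)-guaia-1(10),3-dien-8-yl 4-acetoxy-3-methoxybenzoate
Product: 27 (5R,7R,8S)-guaia-1(10),3-dien-8-yl 4-hydroxy-3-methoxybenzoate
Conditions: K2CO3 (0.2 equiv), MeOH, 0 °C
Reagents that add atoms: none
Why: Transesterification: the aryl acetate is far more electrophilic than the hindered alkyl benzoate, so catalytic carbonate in cold methanol should free only the phenol.

## Compound list

1 | but-2-yne-1,4-diol | OCC#CCO | starting material
2 | 4-[(tert-butyldimethylsilyl)oxy]but-2-yn-1-ol | OCC#CCO[Si](C)(C)C(C)(C)C | intermediate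
3 | isopropenylmagnesium bromide (prop-1-en-2-ylmagnesium bromide) | C=C(C)[Mg]Br | starting material
4 | (2E)-4-[(tert-butyldimethylsilyl)oxy]-2-(prop-1-en-2-yl)but-2-en-1-ol | OC/C(=C/CO[Si](C)(C)C(C)(C)C)C(C)=C | intermediate
5 | (2E)-4-[(tert-butyldimethylsilyl)oxy]-2-(prop-1-en-2-yl)but-2-en-1-yl methanesulfonate | CS(=O)(=O)OC/C(=C/CO[Si](C)(C)C(C)(C)C)C(C)=C | intermediate
6 | {[(2E)-3-(bromomethyl)-4-methylpenta-2,4-dien-1-yl]oxy}(tert-butyl)dimethylsilane | BrC/C(=C/CO[Si](C)(C)C(C)(C)C)C(C)=C | intermediate
7 | N-(propan-2-ylidene)cyclohexanamine (acetone N-cyclohexylimine) | CC(C)=NC1CCCCC1 | starting material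
8 | N-{(5Z)-7-[(tert-butyldimethylsilyl)oxy]-5-(prop-1-en-2-yl)hept-5-en-2-ylidene}cyclohexanamine | CC(CC/C(=C/CO[Si](C)(C)C(C)(C)C)C(C)=C)=NC1CCCCC1 | intermediate
9 | (5Z)-7-[(tert-butyldimethylsilyl)oxy]-5-(prop-1-en-2-yl)hept-5-en-2-one | CC(=O)CC/C(=C/CO[Si](C)(C)C(C)(C)C)C(C)=C | intermediate
10 | (7Z)-9-[(tert-butyldimethylsilyl)oxy]-1,1,1-trifluoro-7-(prop-1-en-2-yl)non-7-ene-2,4-dione | O=C(CC(=O)CC/C(=C/CO[Si](C)(C)C(C)(C)C)C(C)=C)C(F)(F)F | intermediate
11 | (5Z)-7-[(tert-butyldimethylsilyl)oxy]-1-diazo-5-(prop-1-en-2-yl)hept-5-en-2-one | [N-]=[N+]=CC(=O)CC/C(=C/CO[Si](C)(C)C(C)(C)C)C(C)=C | intermediate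
12 | (1S,5S,6S)-6-{[(tert-butyldimethylsilyl)oxy]methyl}-5-(prop-1-en-2-yl)bicyclo[3.1.0]hexan-2-one | C=C(C)[C@]12CCC(=O)[C@H]1[C@@H]2CO[Si](C)(C)C(C)(C)C | intermediate
13 | (1S,5S,6S)-6-{[(tert-butyldimethylsilyl)oxy]methyl}-5-(prop-1-en-2-yl)bicyclo[3.1.0]hex-2-en-2-yl trifluoromethanesulfonate | C=C(C)[C@]12CC=C(OS(=O)(=O)C(F)(F)F)[C@H]1[C@@H]2CO[Si](C)(C)C(C)(C)C | intermediate
14 | tert-butyldimethyl{[(1R,5R,6S)-2-methyl-5-(prop-1-en-2-yl)bicyclo[3.1.0]hex-2-en-6-yl]methoxy}silane | C=C(C)[C@]12CC=C(C)[C@H]1[C@@H]2CO[Si](C)(C)C(C)(C)C | intermediate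
15 | [(1R,5R,6S)-2-methyl-5-(prop-1-en-2-yl)bicyclo[3.1.0]hex-2-en-6-yl]methanol | C=C(C)[C@]12CC=C(C)[C@H]1[C@@H]2CO | intermediate
16 | (1R,5R,6S)-2-methyl-5-(prop-1-en-2-yl)bicyclo[3.1.0]hex-2-ene-6-carbaldehyde | C=C(C)[C@]12CC=C(C)[C@H]1[C@@H]2C=O | intermediate
17 | 2-hydroxy-1-[(1R,5R,6S)-2-methyl-5-(prop-1-en-2-yl)bicyclo[3.1.0]hex-2-en-6-yl]ethan-1-one | C=C(C)[C@]12CC=C(C)[C@H]1[C@@H]2C(=O)CO | intermediate
18 | 2-[(tert-butyldimethylsilyl)oxy]-1-[(1R,5R,6S)-2-methyl-5-(prop-1-en-2-yl)bicyclo[3.1.0]hex-2-en-6-yl]ethan-1-one | C=C(C)[C@]12CC=C(C)[C@H]1[C@@H]2C(=O)CO[Si](C)(C)C(C)(C)C | intermediate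
19 | (1Z)-2-[(tert-butyldimethylsilyl)oxy]-1-[(1R,5R,6S)-2-methyl-5-(prop-1-en-2-yl)bicyclo[3.1.0]hex-2-en-6-yl]ethenyl trifluoromethanesulfonate | C=C(C)[C@]12CC=C(C)[C@H]1[C@@H]2/C(OS(=O)(=O)C(F)(F)F)=C/O[Si](C)(C)C(C)(C)C | intermediate
20 | tert-butyldimethyl({(1E)-3-methyl-2-[(1R,5R,6S)-2-methyl-5-(prop-1-en-2-yl)bicyclo[3.1.0]hex-2-en-6-yl]but-1-en-1-yl}oxy)silane | C=C(C)[C@]12CC=C(C)[C@H]1[C@@H]2/C(C(C)C)=C/O[Si](C)(C)C(C)(C)C | intermediate
21 | (5R,8S)-8-[(tert-butyldimethylsilyl)oxy]guaia-1(10),3,6-triene, i.e. tert-butyl{[(3aR,6S)-3,8-dimethyl-5-(propan-2-yl)-1,3a,6,7-tetrahydroazulen-6-yl]oxy}dimethylsilane | CC(C)(C)[Si](C)(C)O[C@H]1CC(C)=C2CC=C(C)[C@H]2C=C1C(C)C | intermediate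
22 | (5R,8S)-guaia-1(10),3,6-trien-8-ol, i.e. (3aR,6S)-3,8-dimethyl-5-(propan-2-yl)-1,3a,6,7-tetrahydroazulen-6-ol | O[C@H]1CC(C)=C2CC=C(C)[C@H]2C=C1C(C)C | intermediate
23 | (5R,7R,8S)-guaia-1(10),3-dien-8-ol, i.e. (3aR,5R,6S)-3,8-dimethyl-5-(propan-2-yl)-1,3a,4,5,6,7-hexahydroazulen-6-ol | O[C@H]1CC(C)=C2CC=C(C)[C@H]2C[C@@H]1C(C)C | intermediate
24 | vanillic acid (4-hydroxy-3-methoxybenzoic acid) | COc1cc(C(=O)O)ccc1O | starting material
25 | 4-acetoxy-3-methoxybenzoic acid | COc1cc(C(=O)O)ccc1OC(C)=O | intermediate
26 | (5R,7R,8S)-guaia-1(10),3-dien-8-yl 4-acetoxy-3-methoxybenzoate, i.e. (3aR,5R,6S)-3,8-dimethyl-5-(propan-2-yl)-1,3a,4,5,6,7-hexahydroazulen-6-yl 4-(acetyloxy)-3-methoxybenzoate | COc1cc(C(=O)O[C@H]2CC(C)=C3CC=C(C)[C@H]3C[C@@H]2C(C)C)ccc1OC(C)=O | intermediate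
27 | (5R,7R,8S)-guaia-1(10),3-dien-8-yl 4-hydroxy-3-methoxybenzoate, i.e. (3aR,5R,6S)-3,8-dimethyl-5-(propan-2-yl)-1,3a,4,5,6,7-hexahydroazulen-6-yl 4-hydroxy-3-methoxybenzoate | COc1cc(C(=O)O[C@H]2CC(C)=C3CC=C(C)[C@H]3C[C@@H]2C(C)C)ccc1O | target

## Step count and least certain steps

Total: 20 steps. Longest linear sequence: 19 steps (steps 1–17, 19 and 20); step 18 is a one-step side branch.

**Step 15 (key step).** The boat transition state eclipses the isopropyl group on C7 with the methyl group on C10. This may raise the barrier to a temperature at which hydrolysis of the enol ether, loss of E geometry or hydrogen shifts in the triply allylic product compete.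
Fallback: rearrange before the isopropyl group is attached. Setting out from 19, gentle warming in toluene should give the ring-expanded (3aR,6S)-6-[(tert-butyldimethylsilyl)oxy]-3,8-dimethyl-1,3a,6,7-tetrahydroazulen-5-yl trifluoromethanesulfonate F1 in which only a triflate oxygen sits at the internal position of the boat. Coupling of F1 with iPrMgCl under Fe(acac)3 catalysis (trivalent iron, THF/NMP, −30 °C) then comes back to the route at 21.

**Step 13.** Three things may go wrong: incomplete O,O-cis selectivity in the enolisation, 1,4-migration of the silyl group between the two oxygens of the enolate before triflation, and reduction or loss of the oxygen in the following coupling. All three would erode the supply of E-configured 20.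
Fallback: bring in isopropyl and C8 as carbon nucleophiles and let the rearrangement itself select the geometry. Setting out from 16, addition of iPrMgCl should give 2-methyl-1-[(1R,5R,6S)-2-methyl-5-(prop-1-en-2-yl)bicyclo[3.1.0]hex-2-en-6-yl]propan-1-ol F2 as a mixture of carbinol epimers. Dess–Martin oxidation of F2 should give 2-methyl-1-[(1R,5R,6S)-2-methyl-5-(prop-1-en-2-yl)bicyclo[3.1.0]hex-2-en-6-yl]propan-1-one F3 as a single ketone. Van Leusen reductive cyanation of F3 (TosMIC, KOtBu, DME/EtOH) should give 3-methyl-2-[(1R,5S,6R)-2-methyl-5-(prop-1-en-2-yl)bicyclo[3.1.0]hex-2-en-6-yl]butanenitrile F4 as a pair of epimers; the ring descriptors change by substituent priority only. Reduction of F4 with iBu2AlH and hydrolytic work-up should give 3-methyl-2-[(1R,5S,6R)-2-methyl-5-(prop-1-en-2-yl)bicyclo[3.1.0]hex-2-en-6-yl]butanal F5 as the aldehyde. Soft enolisation of F5 (TBSOTf, Et3N, CH2Cl2, 0 °C) gives 20 together with its Z isomer tert-butyldimethyl({(1Z)-3-methyl-2-[(1R,5R,6S)-2-methyl-5-(prop-1-en-2-yl)bicyclo[3.1.0]hex-2-en-6-yl]but-1-en-1-yl}oxy)silane F6 in the same flask. On heating, only 20 should rearrange; F6 is then cleaved back to F5 with fluoride and recycled. The fallback comes back to the route at 20.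

**Step 11.** The carbene adduct of the hindered cyclopropyl aldehyde may form slowly, and 16 may be largely stored as its retro-Claisen valence isomer, so self-condensation of formaldehyde could dominate.
Fallback: nucleophilic hydroxymethylation. Setting out from 16, (iPrO)Me2SiCH2MgCl should give 2-[dimethyl(propan-2-yloxy)silyl]-1-[(1R,5R,6S)-2-methyl-5-(prop-1-en-2-yl)bicyclo[3.1.0]hex-2-en-6-yl]ethan-1-ol F7 as a crude β-hydroxysilane. Tamao oxidation of F7 (H2O2, KF, KHCO3, THF/MeOH) should give 1-[(1R,5R,6S)-2-methyl-5-(prop-1-en-2-yl)bicyclo[3.1.0]hex-2-en-6-yl]ethane-1,2-diol F8 as the diol. TBSCl and imidazole should silylate the primary hydroxyl of F8 to give 2-[(tert-butyldimethylsilyl)oxy]-1-[(1R,5R,6S)-2-methyl-5-(prop-1-en-2-yl)bicyclo[3.1.0]hex-2-en-6-yl]ethan-1-ol F9 as the monosilyl ether. Dess–Martin oxidation of F9 comes back to the route at 18.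

**Step 6.** Face selectivity may be insufficient on a diene-substituted alkene, and carbene addition to the isopropenyl group (six-membered ring mode) may compete.
Fallback: separate ring formation from asymmetric induction. Setting out from 11, Rh2(OAc)4 (divalent rhodium) should give the racemate, that is 12 together with its enantiomer (1R,5R,6R)-6-{[(tert-butyldimethylsilyl)oxy]methyl}-5-(prop-1-en-2-yl)bicyclo[3.1.0]hexan-2-one F10 in equal amounts. Preparative chromatography on a chiral stationary phase removes F10 and comes back to the route at 12.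

**Step 2.** The alkenylmagnesium intermediate carries a silyloxy group in the β-position; elimination to a vinylallene, or slow addition of the hindered Grignard reagent, may occur.
Fallback: remove the leaving group. Setting out from 1, carbomagnesiation with 3 (both hydroxyls as alkoxides) should give (2E)-2-(prop-1-en-2-yl)but-2-ene-1,4-diol F11 as the diol. Monosilylation of F11 at the less hindered hydroxymethyl group (the one on the CH= carbon; TBSCl, imidazole, −40 °C) comes back to the route at 4.

## Further compounds

F1 | step 15 | (3aR,6S)-6-[(tert-butyldimethylsilyl)oxy]-3,8-dimethyl-1,3a,6,7-tetrahydroazulen-5-yl trifluoromethanesulfonate | CC(C)(C)[Si](C)(C)O[C@H]1CC(C)=C2CC=C(C)[C@H]2C=C1OS(=O)(=O)C(F)(F)F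
F2 | step 13 | 2-methyl-1-[(1R,5R,6S)-2-methyl-5-(prop-1-en-2-yl)bicyclo[3.1.0]hex-2-en-6-yl]propan-1-ol (both carbinol epimers) | C=C(C)[C@]12CC=C(C)[C@H]1[C@@H]2C(O)C(C)C
F3 | step 13 | 2-methyl-1-[(1R,5R,6S)-2-methyl-5-(prop-1-en-2-yl)bicyclo[3.1.0]hex-2-en-6-yl]propan-1-one | C=C(C)[C@]12CC=C(C)[C@H]1[C@@H]2C(=O)C(C)C
F4 | step 13 | 3-methyl-2-[(1R,5S,6R)-2-methyl-5-(prop-1-en-2-yl)bicyclo[3.1.0]hex-2-en-6-yl]butanenitrile (both epimers at C2 of the chain) | C=C(C)[C@]12CC=C(C)[C@H]1[C@@H]2C(C#N)C(C)C
F5 | step 13 | 3-methyl-2-[(1R,5S,6R)-2-methyl-5-(prop-1-en-2-yl)bicyclo[3.1.0]hex-2-en-6-yl]butanal (both epimers at C2 of the chain) | C=C(C)[C@]12CC=C(C)[C@H]1[C@@H]2C(C=O)C(C)C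
F6 | step 13 | tert-butyldimethyl({(1Z)-3-methyl-2-[(1R,5R,6S)-2-methyl-5-(prop-1-en-2-yl)bicyclo[3.1.0]hex-2-en-6-yl]but-1-en-1-yl}oxy)silane (Z isomer of 20) | C=C(C)[C@]12CC=C(C)[C@H]1[C@@H]2/C(C(C)C)=C\O[Si](C)(C)C(C)(C)C
F7 | step 11 | 2-[dimethyl(propan-2-yloxy)silyl]-1-[(1R,5R,6S)-2-methyl-5-(prop-1-en-2-yl)bicyclo[3.1.0]hex-2-en-6-yl]ethan-1-ol (both carbinol epimers) | C=C(C)[C@]12CC=C(C)[C@H]1[C@@H]2C(O)C[Si](C)(C)OC(C)C
F8 | step 11 | 1-[(1R,5R,6S)-2-methyl-5-(prop-1-en-2-yl)bicyclo[3.1.0]hex-2-en-6-yl]ethane-1,2-diol (both carbinol epimers) | C=C(C)[C@]12CC=C(C)[C@H]1[C@@H]2C(O)CO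
F9 | step 11 | 2-[(tert-butyldimethylsilyl)oxy]-1-[(1R,5R,6S)-2-methyl-5-(prop-1-en-2-yl)bicyclo[3.1.0]hex-2-en-6-yl]ethan-1-ol (both carbinol epimers) | C=C(C)[C@]12CC=C(C)[C@H]1[C@@H]2C(O)CO[Si](C)(C)C(C)(C)C
F10 | step 6 | (1R,5R,6R)-6-{[(tert-butyldimethylsilyl)oxy]methyl}-5-(prop-1-en-2-yl)bicyclo[3.1.0]hexan-2-one | C=C(C)[C@@]12CCC(=O)[C@@H]1[C@H]2CO[Si](C)(C)C(C)(C)C
F11 | step 2 | (2E)-2-(prop-1-en-2-yl)but-2-ene-1,4-diol | OC/C(=C/CO)C(C)=C
A1 | alternative 1 | 1-diazo-4-[4-methoxy-2-methyl-5-(propan-2-yl)phenyl]butan-2-one | [N-]=[N+]=CC(=O)CCc1cc(C(C)C)c(OC)cc1C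
A2 | alternative 1 | (8aS)-6-methoxy-4-methyl-7-(propan-2-yl)-3,8a-dihydroazulen-1(2H)-one | COC1=CC(C)=C2CCC(=O)[C@H]2C=C1C(C)C
A3 | alternative 2 | germacrone, (3E,7E)-3,7-dimethyl-10-(propan-2-ylidene)cyclodeca-3,7-dien-1-one | C/C1=C\CC/C(C)=C/CC(=C(C)C)C(=O)C1
A4 | alternative 2 | (4S,5S,8S)-8-[(tert-butyldimethylsilyl)oxy]-4,5-epoxygermacra-1(10),7(11)-diene (1(10)E) | CC(C)(C)[Si](C)(C)O[C@H]1C/C(C)=C/CC[C@]2(C)O[C@H]2CC1=C(C)C
A5 | alternative 2 | (4S,5S,8S)-8-[(tert-butyldimethylsilyl)oxy]guaia-1(10),7(11)-dien-4-ol | CC(C)(C)[Si](C)(C)O[C@H]1CC(C)=C2CC[C@](C)(O)[C@H]2CC1=C(C)C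
A6 | alternative 3 | tert-butyldimethyl{[(5S,6R)-3-methyl-6-(propan-2-yl)deca-1,2-dien-8-yn-5-yl]oxy}silane | C=C=C(C)C[C@H](O[Si](C)(C)C(C)(C)C)[C@@H](C(C)C)CC#CC
A7 | alternative 3 | (7R,8S)-8-[(tert-butyldimethylsilyl)oxy]guaia-1(10),4-dien-3-one | CC(C)(C)[Si](C)(C)O[C@H]1CC(C)=C2CC(=O)C(C)=C2C[C@@H]1C(C)C
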